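## Retrosynthetic overview

1. Target 25 comes from the hexadeca-ether 24 by a single global hydrogenolysis.
2. Each of the three interflavan C4–C8 bonds is cut to a C8 aryl bromide of the growing chain (19, 21, 23) and the same flav-3-ene oxide 16. A reductive nickel/titanium coupling opens the oxirane to a C4 benzylic radical and arylates it, so the 3-OH and the 3,4-trans (4α) aryl bond of every catechin unit arise in that one step.
3. The bottom epicatechin unit 19 comes from the same oxide 16 (hydride shift to the flavan-3-one, cis-selective hydride, C8 bromination).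
4. Oxide 16 comes from the (2S)-flav-3-ene 15, made by enantioselective addition of the ring B boronate 14 (from catechol) to chromene acetal 8.
5. Ring order: ring A phenol 4 (resorcinol, C–H borylation/oxidation), then ring C closed as coumarin 6 with ethyl propiolate, then ring B attached at C2, then the oxirane, then chain growth from the bottom unit upward.

Assumption: the (2S,3S)-tartaric-acid-derived catalyst of step 8 is taken to give the (2S)-flavene 15; if a test run shows the opposite sense, its (2R,3R) antipode is used.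

Notation: "protected" catechin or epicatechin units carry 4-methylbenzyl ethers on O5 and O7 (ring A) and benzyl ethers on O3' and O4' (ring B); every 3-OH is free; flavan numbering is used throughout.

## Route

Step 1
Reactants: 1 resorcinol
Product: 2 1,3-bis[(4-methylbenzyl)oxy]benzene
Conditions: 4-methylbenzyl bromide (2.2 equiv), K2CO3 (3 equiv), DMF, 60 °C
Reagents that add atoms: 4-methylbenzyl bromide, Cc1ccc(CBr)cc1
Why: Williamson etherification of both phenols; the para-methyl groups leave the protecting-group rings without any C–H free of an ortho substituent, which makes the borylation of step 2 site-selective, and the ethers still cleave by hydrogenolysis.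

Step 2
Reactants: 2 1,3-bis[(4-methylbenzyl)oxy]benzene
Product: 4 3,5-bis[(4-methylbenzyl)oxy]phenol, via arylboronic pinacol ester 3 (not isolated)
Conditions: [Ir(OMe)(cod)]2 (1.5 mol%), 4,4'-di-tert-butyl-2,2'-bipyridine (3 mol%), B2pin2 (0.55 equiv), THF, 60 °C; then Oxone, acetone/H2O, rt
Reagents that add atoms: bis(pinacolato)diboron, CC1(C)OB(OC1(C)C)B1OC(C)(C)C(C)(C)O1; potassium peroxymonosulfate (Oxone), [K+].OOS(=O)(=O)[O-]
Why: Sterically governed iridium-catalysed aromatic C–H borylation takes place only at C5, the single C–H with no ortho substituent, and oxidation of the C–B bond (one-pot borylation/oxidation) delivers the third ring A oxygen.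

Step 3
Reactants: 4 3,5-bis[(4-methylbenzyl)oxy]phenol; 5 ethyl propiolate
Product: 6 5,7-bis[(4-methylbenzyl)oxy]-2H-chromen-2-one
Conditions: Pd(OAc)2 (5 mol%), NaOAc, HCO2H/CH2Cl2, rt
Reagents that add atoms: none
Why: Palladium-catalysed ortho-hydroarylation of the alkynoate by the electron-rich phenol followed by lactonisation (Trost-type coumarin synthesis, a mild Pechmann variant) closes ring C and brings in C2, C3 and C4.

Step 4
Reactants: 6 5,7-bis[(4-methylbenzyl)oxy]-2H-chromen-2-one
Product: 8 2-ethoxy-5,7-bis[(4-methylbenzyl)oxy]-2H-chromene (racemic), via lactol 7 (not isolated)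
Conditions: i-Bu2AlH (1.1 equiv), CH2Cl2, −78 °C; aqueous Rochelle salt; crude lactol in EtOH, PPTS (cat.), rt
Reagents that add atoms: ethanol, CCO
Why: Half-reduction of the lactone to the lactol and acid-catalysed acetalisation through the stabilised benzopyrylium ion give the chromene acetal, whose stereocentre is of no consequence because step 8 ionises it again.

Step 5
Reactants: 9 catechol
Product: 10 1,2-bis(benzyloxy)benzene
Conditions: BnBr (2.2 equiv), K2CO3 (3 equiv), DMF, 60 °C
Reagents that add atoms: benzyl bromide, BrCc1ccccc1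
Why: Williamson etherification protects both ring B phenols as hydrogenolysable benzyl ethers.

Step 6
Reactants: 10 1,2-bis(benzyloxy)benzene
Product: 11 4-bromo-1,2-bis(benzyloxy)benzene
Conditions: NBS (1.0 equiv), MeCN, 0 °C to rt
Reagents that add atoms: N-bromosuccinimide, O=C1CCC(=O)N1Br
Why: Electrophilic aromatic bromination occurs para to one ether oxygen, the only activated and unhindered position of the catechol diether.

Step 7
Reactants: 11 4-bromo-1,2-bis(benzyloxy)benzene
Product: 14 diethyl [3,4-bis(benzyloxy)phenyl]boronate, via aryllithium 12 (not isolated), via lithium aryltriethoxyborate 13 (not isolated)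
Conditions: n-BuLi (1.05 equiv), THF, −78 °C; B(OEt)3 (1.2 equiv); HCl in Et2O (1.05 equiv), −78 °C to rt; filter, concentrate
Reagents that add atoms: n-butyllithium, [Li]CCCC; triethyl borate, CCOB(OCC)OCC
Why: Bromine–lithium exchange, borylation to the ate complex and anhydrous protonolysis give the exchangeable diethyl boronate that the chiral catalyst of step 8 needs.

Step 8
Reactants: 8 2-ethoxy-5,7-bis[(4-methylbenzyl)oxy]-2H-chromene; 14 diethyl [3,4-bis(benzyloxy)phenyl]boronate (1.5 equiv)
Product: 15 (2S)-2-[3,4-bis(benzyloxy)phenyl]-5,7-bis[(4-methylbenzyl)oxy]-2H-chromene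
Conditions: (2S,3S)-tartaric-acid-derived N,N-dibenzyl dihydroxy monoamide acid (10 mol%), Ce(OTf)4 (5 mol%), EtOAc, −20 °C
Reagents that add atoms: none
Why: Enantioselective boronate addition to a chromene acetal (Schaus-type, Petasis-like arylation): the boronate exchanges onto the chiral hydroxy acid, the Lewis-acid-activated dioxaborolanone ionises the acetal to the benzopyrylium ion and the resulting ate complex delivers the aryl group to one face of C2, which sets the C2 stereocentre (the spatial arrangement of 2R-catechin; the descriptor is S here only because C3 is sp2).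

Step 9
Reactants: 15 (2S)-2-[3,4-bis(benzyloxy)phenyl]-5,7-bis[(4-methylbenzyl)oxy]-2H-chromene
Product: 16 (2R,3S,4S)-2-[3,4-bis(benzyloxy)phenyl]-3,4-epoxy-5,7-bis[(4-methylbenzyl)oxy]chromane (oxirane oxygen anti to the 2-aryl group)
Conditions: DMDO (1.1 equiv, in acetone), CH2Cl2, −40 to −20 °C; evaporate cold, use crude at once
Reagents that add atoms: dimethyldioxirane, CC1(C)OO1
Why: Concerted oxygen transfer (dioxirane epoxidation) to the electron-rich C3=C4 bond on the face anti to the pseudo-axial 2-aryl group sets C3 and C4 as the 2,3-trans oxirane under neutral conditions with only acetone as by-product.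

Step 10
Reactants: 16 (2R,3S,4S)-2-[3,4-bis(benzyloxy)phenyl]-3,4-epoxy-5,7-bis[(4-methylbenzyl)oxy]chromane
Product: 18 (2R,3R)-2-[3,4-bis(benzyloxy)phenyl]-5,7-bis[(4-methylbenzyl)oxy]chroman-3-ol (protected epicatechin), via flavan-3-one 17 (not isolated)
Conditions: ZnI2 (10 mol%), THF, −20 to 0 °C; then LiBH(s-Bu)3 (1.5 equiv), −78 °C; H2O
Reagents that add atoms: none
Why: Lewis-acid Meinwald rearrangement (C4 benzylic cation, 1,2-hydride shift from C3) gives the flavan-3-one with C2 untouched, and the bulky hydride then attacks anti to the 2-aryl group so that the new 3-OH is cis to it (3R, epicatechin series).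

Step 11
Reactants: 18 (2R,3R)-2-[3,4-bis(benzyloxy)phenyl]-5,7-bis[(4-methylbenzyl)oxy]chroman-3-ol
Product: 19 (2R,3R)-8-bromo-2-[3,4-bis(benzyloxy)phenyl]-5,7-bis[(4-methylbenzyl)oxy]chroman-3-ol
Conditions: NBS (1.0 equiv), CH2Cl2, −78 °C to rt
Reagents that add atoms: N-bromosuccinimide, O=C1CCC(=O)N1Br
Why: Electrophilic aromatic bromination goes to C8, the ring A position flanked by only one benzyl-type ether, as is the rule for 5,7-di-O-benzylflavan-3-ols.

Step 12
Reactants: 19 (2R,3R)-8-bromo-2-[3,4-bis(benzyloxy)phenyl]-5,7-bis[(4-methylbenzyl)oxy]chroman-3-ol; 16 flav-3-ene oxide (2 equiv)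
Product: 20 protected catechin-(4α→8)-epicatechin (upper unit 2R,3S with the C4–C8 bond trans to its 3-OH and cis to its 2-aryl group; lower unit 2R,3R)
Conditions: NiCl2(dme) (10 mol%), 2,2'-bipyridine (10 mol%), Cp2TiCl2 (20 mol%), Mn powder (3 equiv), Et3N·HCl (1.5 equiv), DMPU/THF, rt; 16 added over 2 h
Reagents that add atoms: none
Why: Proposed new method: trivalent titanium (Cp2TiCl from Cp2TiCl2/Mn) opens the oxirane homolytically at the benzylic C4–O bond, the C4 radical is captured by the arylnickel bromide formed from 19 and zerovalent nickel, and reductive elimination on the face anti to the C3 titanoxy group gives the C4–C8 bond trans to the 3-OH and cis to the 2-aryl group (4α) while C3 keeps the oxirane configuration; the closest known reaction type is the nickel/titanocene co-catalysed reductive cross-electrophile coupling of epoxides with aryl bromides, which gives trans-2-arylcycloalkanols and opens styrene oxides at the benzylic carbon, and the new demand here is a doubly ortho-oxygenated aryl bromide together with an acid-labile benzopyran oxide.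

Step 13
Reactants: 20 protected catechin-(4α→8)-epicatechin
Product: 21 protected 8-bromocatechin-(4α→8)-epicatechin (bromine at C8 of the upper unit)
Conditions: NBS (1.0 equiv), CH2Cl2, −78 to −20 °C
Reagents that add atoms: N-bromosuccinimide, O=C1CCC(=O)N1Br
Why: Electrophilic aromatic bromination takes the only free C8 position (upper unit), flanked by one ether and the ring oxygen, whereas both C6 positions lie between two bulky 4-methylbenzyloxy groups, the same preference that makes the monomer bromination C8-selective.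

Step 14
Reactants: 21 protected 8-bromocatechin-(4α→8)-epicatechin; 16 flav-3-ene oxide (2 equiv)
Product: 22 protected catechin-(4α→8)-catechin-(4α→8)-epicatechin
Conditions: NiCl2(dme) (15 mol%), 2,2'-bipyridine (15 mol%), Cp2TiCl2 (25 mol%), Mn powder (3 equiv), Et3N·HCl (1.5 equiv), DMPU/THF, rt; 16 added over 2 h
Reagents that add atoms: none
Why: Proposed new method: the same radical ring-opening arylation as in step 12 (closest known type: nickel/titanocene co-catalysed epoxide–aryl bromide cross-electrophile coupling), the C4 radical from 16 being captured by the arylnickel species from 21 anti to the titanoxy group, which again sets the 3-OH (from the oxirane) and the 3,4-trans C4–C8 bond of the new unit.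

Step 15
Reactants: 22 protected catechin-(4α→8)-catechin-(4α→8)-epicatechin
Product: 23 protected 8-bromocatechin-(4α→8)-catechin-(4α→8)-epicatechin (bromine at C8 of the top unit)
Conditions: NBS (1.0 equiv), CH2Cl2, −78 to −20 °C
Reagents that add atoms: N-bromosuccinimide, O=C1CCC(=O)N1Br
Why: Electrophilic aromatic bromination again takes the single free C8 position (top unit) in preference to the three doubly flanked C6 positions.

Step 16
Reactants: 23 protected 8-bromocatechin-(4α→8)-catechin-(4α→8)-epicatechin; 16 flav-3-ene oxide (2.5 equiv)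
Product: 24 protected catechin-(4α→8)-catechin-(4α→8)-catechin-(4α→8)-epicatechin
Conditions: NiCl2(dme) (20 mol%), 2,2'-bipyridine (20 mol%), Cp2TiCl2 (30 mol%), Mn powder (3 equiv), Et3N·HCl (1.5 equiv), DMPU/THF, rt; 16 added over 2 h
Reagents that add atoms: none
Why: Proposed new method: third use of the radical ring-opening arylation of step 12 (closest known type: nickel/titanocene co-catalysed epoxide–aryl bromide cross-electrophile coupling), with capture of the C4 radical by the arylnickel species from 23 anti to the titanoxy group setting C3 and C4 of the top unit (2R,3S, 4α).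

Step 17
Reactants: 24 protected catechin-(4α→8)-catechin-(4α→8)-catechin-(4α→8)-epicatechin
Product: 25 catechin-(4α→8)-catechin-(4α→8)-catechin-(4α→8)-epicatechin (CNP0236700.7)
Conditions: H2 (1 atm), Pd(OH)2/C, THF/MeOH/H2O, rt; filter, lyophilise
Reagents that add atoms: none
Why: Catalytic hydrogenolysis of all sixteen benzylic C–O bonds under neutral conditions leaves the acid- and base-sensitive interflavan bonds and every stereocentre untouched.

## Compound list

1 | resorcinol | Oc1cccc(O)c1 | starting material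
2 | 1,3-bis[(4-methylbenzyl)oxy]benzene | Cc1ccc(COc2cccc(OCc3ccc(C)cc3)c2)cc1 | intermediate
3 | 2-{3,5-bis[(4-methylbenzyl)oxy]phenyl}-4,4,5,5-tetramethyl-1,3,2-dioxaborolane (not isolated) | Cc1ccc(COc2cc(OCc3ccc(C)cc3)cc(B3OC(C)(C)C(C)(C)O3)c2)cc1 | intermediate
4 | 3,5-bis[(4-methylbenzyl)oxy]phenol | Cc1ccc(COc2cc(O)cc(OCc3ccc(C)cc3)c2)cc1 | intermediate
5 | ethyl propiolate | C#CC(=O)OCC | starting material
6 | 5,7-bis[(4-methylbenzyl)oxy]-2H-chromen-2-one | O=C1C=Cc2c(OCc3ccc(C)cc3)cc(OCc3ccc(C)cc3)cc2O1 | intermediate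
7 | 5,7-bis[(4-methylbenzyl)oxy]-2H-chromen-2-ol, racemic lactol (not isolated) | OC1C=Cc2c(OCc3ccc(C)cc3)cc(OCc3ccc(C)cc3)cc2O1 | intermediate
8 | 2-ethoxy-5,7-bis[(4-methylbenzyl)oxy]-2H-chromene, racemic | CCOC1C=Cc2c(OCc3ccc(C)cc3)cc(OCc3ccc(C)cc3)cc2O1 | intermediate
9 | catechol | Oc1ccccc1O | starting material
10 | 1,2-bis(benzyloxy)benzene | c1ccc(COc2ccccc2OCc2ccccc2)cc1 | intermediate
11 | 4-bromo-1,2-bis(benzyloxy)benzene | Brc1ccc(OCc2ccccc2)c(OCc2ccccc2)c1 | intermediate
12 | [3,4-bis(benzyloxy)phenyl]lithium (not isolated) | [Li]c1ccc(OCc2ccccc2)c(OCc2ccccc2)c1 | intermediate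
13 | lithium [3,4-bis(benzyloxy)phenyl]triethoxyborate (not isolated) | [Li+].CCO[B-](OCC)(OCC)c1ccc(OCc2ccccc2)c(OCc2ccccc2)c1 | intermediate
14 | diethyl [3,4-bis(benzyloxy)phenyl]boronate | CCOB(OCC)c1ccc(OCc2ccccc2)c(OCc2ccccc2)c1 | intermediate
15 | (2S)-2-[3,4-bis(benzyloxy)phenyl]-5,7-bis[(4-methylbenzyl)oxy]-2H-chromene | c1c(OCc3ccc(C)cc3)cc(OCc3ccc(C)cc3)c2c1O[C@H](c1ccc(OCc3ccccc3)c(OCc3ccccc3)c1)C=C2 | intermediate
16 | (2R,3S,4S)-2-[3,4-bis(benzyloxy)phenyl]-3,4-epoxy-5,7-bis[(4-methylbenzyl)oxy]chromane, oxirane anti to the 2-aryl group | c1c(OCc3ccc(C)cc3)cc(OCc3ccc(C)cc3)c2c1O[C@H](c1ccc(OCc3ccccc3)c(OCc3ccccc3)c1)[C@@H](O3)[C@H]23 | intermediate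
17 | (2R)-2-[3,4-bis(benzyloxy)phenyl]-5,7-bis[(4-methylbenzyl)oxy]chroman-3-one (not isolated) | c1c(OCc3ccc(C)cc3)cc(OCc3ccc(C)cc3)c2c1O[C@H](c1ccc(OCc3ccccc3)c(OCc3ccccc3)c1)C(=O)C2 | intermediate
18 | (2R,3R)-2-[3,4-bis(benzyloxy)phenyl]-5,7-bis[(4-methylbenzyl)oxy]chroman-3-ol, protected epicatechin (2,3-cis) | c1c(OCc3ccc(C)cc3)cc(OCc3ccc(C)cc3)c2c1O[C@H](c1ccc(OCc3ccccc3)c(OCc3ccccc3)c1)[C@H](O)C2 | intermediate
19 | (2R,3R)-8-bromo-2-[3,4-bis(benzyloxy)phenyl]-5,7-bis[(4-methylbenzyl)oxy]chroman-3-ol | Brc1c(OCc3ccc(C)cc3)cc(OCc3ccc(C)cc3)c2c1O[C@H](c1ccc(OCc3ccccc3)c(OCc3ccccc3)c1)[C@H](O)C2 | intermediate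
20 | protected catechin-(4α→8)-epicatechin; upper unit 2R,3S, 3,4-trans; lower unit 2R,3R | c1c(OCc3ccc(C)cc3)cc(OCc3ccc(C)cc3)c2c1O[C@H](c1ccc(OCc3ccccc3)c(OCc3ccccc3)c1)[C@@H](O)[C@@H]2c1c(OCc3ccc(C)cc3)cc(OCc3ccc(C)cc3)c2c1O[C@H](c1ccc(OCc3ccccc3)c(OCc3ccccc3)c1)[C@H](O)C2 | intermediate
21 | protected 8-bromocatechin-(4α→8)-epicatechin, bromine at C8 of the upper unit | Brc1c(OCc3ccc(C)cc3)cc(OCc3ccc(C)cc3)c2c1O[C@H](c1ccc(OCc3ccccc3)c(OCc3ccccc3)c1)[C@@H](O)[C@@H]2c1c(OCc3ccc(C)cc3)cc(OCc3ccc(C)cc3)c2c1O[C@H](c1ccc(OCc3ccccc3)c(OCc3ccccc3)c1)[C@H](O)C2 | intermediate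
22 | protected catechin-(4α→8)-catechin-(4α→8)-epicatechin; catechin units 2R,3S, 3,4-trans; epicatechin unit 2R,3R | c1c(OCc3ccc(C)cc3)cc(OCc3ccc(C)cc3)c2c1O[C@H](c1ccc(OCc3ccccc3)c(OCc3ccccc3)c1)[C@@H](O)[C@@H]2c1c(OCc3ccc(C)cc3)cc(OCc3ccc(C)cc3)c2c1O[C@H](c1ccc(OCc3ccccc3)c(OCc3ccccc3)c1)[C@@H](O)[C@@H]2c1c(OCc3ccc(C)cc3)cc(OCc3ccc(C)cc3)c2c1O[C@H](c1ccc(OCc3ccccc3)c(OCc3ccccc3)c1)[C@H](O)C2 | intermediate
23 | protected 8-bromocatechin-(4α→8)-catechin-(4α→8)-epicatechin, bromine at C8 of the top unit | Brc1c(OCc3ccc(C)cc3)cc(OCc3ccc(C)cc3)c2c1O[C@H](c1ccc(OCc3ccccc3)c(OCc3ccccc3)c1)[C@@H](O)[C@@H]2c1c(OCc3ccc(C)cc3)cc(OCc3ccc(C)cc3)c2c1O[C@H](c1ccc(OCc3ccccc3)c(OCc3ccccc3)c1)[C@@H](O)[C@@H]2c1c(OCc3ccc(C)cc3)cc(OCc3ccc(C)cc3)c2c1O[C@H](c1ccc(OCc3ccccc3)c(OCc3ccccc3)c1)[C@H](O)C2 | intermediate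
24 | protected catechin-(4α→8)-catechin-(4α→8)-catechin-(4α→8)-epicatechin; eight 4-methylbenzyl and eight benzyl ethers, four free 3-OH | c1c(OCc3ccc(C)cc3)cc(OCc3ccc(C)cc3)c2c1O[C@H](c1ccc(OCc3ccccc3)c(OCc3ccccc3)c1)[C@@H](O)[C@@H]2c1c(OCc3ccc(C)cc3)cc(OCc3ccc(C)cc3)c2c1O[C@H](c1ccc(OCc3ccccc3)c(OCc3ccccc3)c1)[C@@H](O)[C@@H]2c1c(OCc3ccc(C)cc3)cc(OCc3ccc(C)cc3)c2c1O[C@H](c1ccc(OCc3ccccc3)c(OCc3ccccc3)c1)[C@@H](O)[C@@H]2c1c(OCc3ccc(C)cc3)cc(OCc3ccc(C)cc3)c2c1O[C@H](c1ccc(OCc3ccccc3)c(OCc3ccccc3)c1)[C@H](O)C2 | intermediate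
25 | catechin-(4α→8)-catechin-(4α→8)-catechin-(4α→8)-epicatechin (CNP0236700.7); three upper units 2R,3S with 3,4-trans C4–C8 bonds, bottom unit 2R,3R | Oc1cc(O)c2c(c1)O[C@H](c1ccc(O)c(O)c1)[C@@H](O)[C@@H]2c1c(O)cc(O)c2c1O[C@H](c1ccc(O)c(O)c1)[C@@H](O)[C@@H]2c1c(O)cc(O)c2c1O[C@H](c1ccc(O)c(O)c1)[C@@H](O)[C@@H]2c1c(O)cc(O)c2c1O[C@H](c1ccc(O)c(O)c1)[C@H](O)C2 | target

## Step count and risks

Total steps: 17. Longest linear sequence: 14 steps (1, 2, 3, 4, 8, 9, 10, 11, 12, 13, 14, 15, 16, 17, from resorcinol).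

Steps most likely to fail:

Step 12 (and its repeats, steps 14 and 16). The oxide 16 may rearrange or hydrolyse faster than trivalent titanium opens it, and the hindered arylnickel species may capture the C4 radical slowly.

Step 8. The very electron-rich acetal may give low enantioselectivity or react sluggishly with the chiral boronate complex. The fallback sets out from boronate 14 and acetal 8: 14 is hydrolysed with water to [3,4-bis(benzyloxy)phenyl]boronic acid F1, which is coupled with 8 under Ni(cod)2/PPh3 in dioxane (base-free coupling through a nickel allyl formed by C–O oxidative addition) to give racemic 2-[3,4-bis(benzyloxy)phenyl]-5,7-bis[(4-methylbenzyl)oxy]-2H-chromene F2. The enantiomers are separated by preparative chiral SFC, and the (2S)-enantiomer is 15, where the fallback rejoins the route.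

Step 10. The telescoped rearrangement may give ring-contracted aldehyde or epimerise C2 of the ketone before reduction. The fallback sets out from flavene 15: hydroboration with BH3·THF (boron to C3, anti to the 2-aryl group) gives the alkylborane F3, which is oxidised in the same flask with NaOH/H2O2 to (2R,3S)-2-[3,4-bis(benzyloxy)phenyl]-5,7-bis[(4-methylbenzyl)oxy]chroman-3-ol F4 (protected catechin). Dess–Martin periodinane then gives the ketone 17, now isolated, where the fallback rejoins the route; separate reduction with LiBH(s-Bu)3 at −78 °C gives 18.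

Further compounds

F1 | step 8 | [3,4-bis(benzyloxy)phenyl]boronic acid | OB(O)c1ccc(OCc2ccccc2)c(OCc2ccccc2)c1
F2 | step 8 | racemic 2-[3,4-bis(benzyloxy)phenyl]-5,7-bis[(4-methylbenzyl)oxy]-2H-chromene | c1c(OCc3ccc(C)cc3)cc(OCc3ccc(C)cc3)c2c1OC(c1ccc(OCc3ccccc3)c(OCc3ccccc3)c1)C=C2
F3 | step 10 | (2S,3S)-3-boranyl-2-[3,4-bis(benzyloxy)phenyl]-5,7-bis[(4-methylbenzyl)oxy]chromane (not isolated) | c1c(OCc3ccc(C)cc3)cc(OCc3ccc(C)cc3)c2c1O[C@H](c1ccc(OCc3ccccc3)c(OCc3ccccc3)c1)[C@@H](B)C2
F4 | step 10 | (2R,3S)-2-[3,4-bis(benzyloxy)phenyl]-5,7-bis[(4-methylbenzyl)oxy]chroman-3-ol, protected catechin (2,3-trans) | c1c(OCc3ccc(C)cc3)cc(OCc3ccc(C)cc3)c2c1O[C@H](c1ccc(OCc3ccccc3)c(OCc3ccccc3)c1)[C@@H](O)C2
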